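**Plan**

1. The target is a dihydrochalcone. Ring A is the 5,7-dihydroxy-2,2-dimethylchroman with the ketone on C6; ring B is the 2,2-dimethylchroman with the chain on its C6 (C6'). The retrosynthesis cuts the C(=O)–Cα bond. The aryl C=O and the benzylic Cβ stand in a 1,3-relationship, so they are treated as a β-hydroxy ketone hidden in a 3,5-diaryl-2-isoxazoline.
2. The isoxazoline is cut into a ring A nitrile oxide and the ring B styrene, 2,2-dimethyl-6-vinylchroman. The dipole carbon sits on C6 between the oxygens on C5 and C7, and these two flanking groups keep the dipole from dimerising. Both pyran rings are cut back to aryl 1,1-dimethylpropargyl ethers.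
3. Forward, each dimethylpyran ring is closed first by a propargyl ether Claisen cascade on a hydroxybenzaldehyde and then saturated. Ring A is benzylated and its formyl group is taken to the nitrile oxide; the formyl group of ring B becomes the vinyl group.
4. The [3+2] cycloaddition joins the halves and closes the temporary isoxazoline. N–O hydrogenolysis with hydrolysis, dehydration and one last hydrogenation (C=C reduction and loss of both benzyl groups) then give the target.
5. The target has no stereocentre. The only one made on the way (C5 of the isoxazoline, the later Cβ) is racemic and is erased at the chalcone stage.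

Key step: step 11

Assumption: nitrile oxide 9 is taken to be isolable, like other 2,6-dioxygenated aryl nitrile oxides; if it keeps poorly, it would be carried into step 11 as a freshly prepared solution with no change to the route. Locants follow chroman numbering (O1, C2 … C8a).

**Ring A: the nitrile oxide**

Step 1
Reactants: 1 2,4,6-trihydroxybenzaldehyde; 2 3-chloro-3-methylbut-1-yne
Product: 3 2,6-dihydroxy-4-[(2-methylbut-3-yn-2-yl)oxy]benzaldehyde
Conditions: DBU (1.05 equiv), CuCl2·2H2O (cat.), MeCN, −5 to 0 °C
Reagents that add atoms: none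
Why: Copper-catalysed O-propargylation of a phenoxide (Williamson-type ether synthesis), in which one equivalent of base should ionise only the 4-hydroxyl, the most acidic one and the only one not hydrogen-bonded to the formyl group, so that the tertiary propargyl group enters there.

Step 2
Reactants: 3 2,6-dihydroxy-4-[(2-methylbut-3-yn-2-yl)oxy]benzaldehyde
Product: 5 5,7-dihydroxy-2,2-dimethyl-2H-chromene-6-carbaldehyde, via allenylphenol 4 (not isolated)
Conditions: DMF, 140 °C
Reagents that add atoms: none
Why: Aryl propargyl ether Claisen rearrangement, in which the [3,3] shift to C3 (C5 is equivalent) and rearomatisation give allenylphenol 4, whose [1,5]-hydrogen shift and oxa-6π electrocyclisation close the pyran on the former ether oxygen and leave the formyl group on C6 between the two free hydroxyls.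

Step 3
Reactants: 5 5,7-dihydroxy-2,2-dimethyl-2H-chromene-6-carbaldehyde
Product: 6 5,7-dihydroxy-2,2-dimethylchroman-6-carbaldehyde
Conditions: H2 (1 atm), 10% Pd/C, EtOAc, rt
Reagents that add atoms: none
Why: Heterogeneous hydrogenation of the styrene-type C3=C4 bond, while the formyl group, deactivated by three donor oxygens and chelated by both ortho hydroxyls, should stay untouched at one atmosphere.

Step 4
Reactants: 6 5,7-dihydroxy-2,2-dimethylchroman-6-carbaldehyde
Product: 7 5,7-bis(benzyloxy)-2,2-dimethylchroman-6-carbaldehyde
Conditions: BnBr (2.5 equiv), K2CO3 (3 equiv), DMF, 60 °C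
Reagents that add atoms: benzyl bromide, BrCc1ccccc1
Why: Williamson etherification of both chelated phenols with excess bromide in a dipolar aprotic solvent; benzyl is chosen because the last hydrogenation removes it without a separate step and because two ortho ethers are what shield the later dipole.

Step 5
Reactants: 7 5,7-bis(benzyloxy)-2,2-dimethylchroman-6-carbaldehyde
Product: 8 (E)-5,7-bis(benzyloxy)-2,2-dimethylchroman-6-carbaldehyde oxime
Conditions: NH2OH·HCl, NaOAc, EtOH/H2O, 70 °C
Reagents that add atoms: hydroxylamine hydrochloride, Cl.NO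
Why: Oxime condensation of an aryl aldehyde, which should give the E isomer because the hydroxyl then points away from the doubly ortho-substituted ring.

Step 6
Reactants: 8 (E)-5,7-bis(benzyloxy)-2,2-dimethylchroman-6-carbaldehyde oxime
Product: 9 5,7-bis(benzyloxy)-2,2-dimethylchroman-6-carbonitrile oxide
Conditions: PhI(OAc)2 (1.1 equiv), TFA (cat.), MeOH, 0 °C; NaHCO3 wash, crystallise, store cold
Reagents that add atoms: none
Why: Dehydrogenation of an aldoxime to the nitrile oxide with a hypervalent iodine oxidant, which avoids the electrophilic halogen that could attack the free C8 position of the electron-rich ring, while the benzyloxy groups on C5 and C7 block dimerisation to the furoxan and should make 9 isolable.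

**Ring B: the styrene**

Step 7
Reactants: 10 4-hydroxybenzaldehyde; 2 3-chloro-3-methylbut-1-yne
Product: 11 4-[(2-methylbut-3-yn-2-yl)oxy]benzaldehyde
Conditions: DBU (1.2 equiv), CuCl2·2H2O (cat.), MeCN, 0 °C
Reagents that add atoms: none
Why: The same copper-catalysed O-propargylation (Williamson-type ether synthesis), here on a single acidic phenol, so no site selectivity is needed.

Step 8
Reactants: 11 4-[(2-methylbut-3-yn-2-yl)oxy]benzaldehyde
Product: 13 2,2-dimethyl-2H-chromene-6-carbaldehyde, via allenylphenol 12 (not isolated)
Conditions: N,N-diethylaniline, 190 °C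
Reagents that add atoms: none
Why: Aryl propargyl ether Claisen rearrangement to the position ortho to oxygen, followed by [1,5]-hydrogen shift and oxa-6π electrocyclisation of allenylphenol 12, which places the formyl group para to the ring oxygen, at C6.

Step 9
Reactants: 13 2,2-dimethyl-2H-chromene-6-carbaldehyde
Product: 14 2,2-dimethylchroman-6-carbaldehyde
Conditions: H2 (1 atm), 5% Pd/C, EtOAc, rt, stopped after one equivalent of H2
Reagents that add atoms: none
Why: Heterogeneous hydrogenation, in which the cis-disubstituted styrene-type double bond should be reduced faster than the para-alkoxy aryl aldehyde when the uptake is limited to one equivalent.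

Step 10
Reactants: 14 2,2-dimethylchroman-6-carbaldehyde
Product: 15 2,2-dimethyl-6-vinylchroman
Conditions: MePPh3Br (1.3 equiv), KOtBu (1.25 equiv), THF, 0 °C to rt
Reagents that add atoms: methyltriphenylphosphonium bromide, [Br-].C[P+](c1ccccc1)(c1ccccc1)c1ccccc1
Why: Wittig methylenation of a non-enolisable aryl aldehyde with the unstabilised ylide, giving the terminal alkene with no geometry issue.

**Union and unmasking**

Step 11
Reactants: 9 5,7-bis(benzyloxy)-2,2-dimethylchroman-6-carbonitrile oxide; 15 2,2-dimethyl-6-vinylchroman (1.2 equiv)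
Product: 16 racemic 3-[5,7-bis(benzyloxy)-2,2-dimethylchroman-6-yl]-5-(2,2-dimethylchroman-6-yl)-4,5-dihydroisoxazole
Conditions: toluene, BHT (trace), 60 °C
Reagents that add atoms: none
Why: This is a concerted Huisgen 1,3-dipolar cycloaddition in which the C≡N–O dipole of 9 and the vinyl π bond of 15 combine suprafacially in a thermal six-electron process, forming the C3–C4 bond (the future C(=O)–Cα bond) and the temporary O1–C5 bond (O–Cβ) at once. The closest known reaction type is the addition of isolable hindered aryl nitrile oxides, such as mesitonitrile oxide, to styrenes. The isoxazoline ring is closed by this intermolecular [3+2] cycloaddition itself, so no separate cyclisation mode has to be met. The one new stereocentre, C5 of the isoxazoline, has no controlling element and forms as the racemate, which is harmless because it is erased in step 13 and becomes a methylene in step 14. The step needs regioselectivity for the 5-aryl isomer, secured by the monosubstituted alkene, whose unsubstituted terminus is less hindered and carries the larger HOMO coefficient and so bonds to the dipole carbon. It also needs chemoselectivity over furoxan formation, secured by the benzyloxy groups on C5 and C7 that flank the dipole, and the temperature is kept well below that at which hindered nitrile oxides isomerise to isocyanates.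

Step 12
Reactants: 16 racemic 3-[5,7-bis(benzyloxy)-2,2-dimethylchroman-6-yl]-5-(2,2-dimethylchroman-6-yl)-4,5-dihydroisoxazole
Product: 18 racemic 1-[5,7-bis(benzyloxy)-2,2-dimethylchroman-6-yl]-3-(2,2-dimethylchroman-6-yl)-3-hydroxypropan-1-one, via beta-hydroxy ketimine 17 (not isolated)
Conditions: H2 (1 atm), Raney Ni, B(OH)3 (3 equiv), MeOH/THF/H2O 5:2:1, rt
Reagents that add atoms: water, O
Why: Reductive N–O cleavage of a 2-isoxazoline over Raney Ni in a boric acid buffer, in which hydrogenolysis of the weak N–O bond gives ketimine 17 and the buffered aqueous medium hydrolyses it to the ketone before the C=N bond is reduced, under conditions mild enough to leave the benzyl ethers.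

Step 13
Reactants: 18 racemic 1-[5,7-bis(benzyloxy)-2,2-dimethylchroman-6-yl]-3-(2,2-dimethylchroman-6-yl)-3-hydroxypropan-1-one
Product: 19 (E)-1-[5,7-bis(benzyloxy)-2,2-dimethylchroman-6-yl]-3-(2,2-dimethylchroman-6-yl)prop-2-en-1-one
Conditions: TsOH·H2O (cat.), toluene, 80 °C
Reagents that add atoms: none
Why: Acid-catalysed E1 dehydration of a β-hydroxy ketone through the para-alkoxybenzyl cation, which should give the conjugated E-enone; with both ring A phenols benzylated, no flavanone can form.

Step 14
Reactants: 19 (E)-1-[5,7-bis(benzyloxy)-2,2-dimethylchroman-6-yl]-3-(2,2-dimethylchroman-6-yl)prop-2-en-1-one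
Product: 21 1-(5,7-dihydroxy-2,2-dimethylchroman-6-yl)-3-(2,2-dimethylchroman-6-yl)propan-1-one (target), via dibenzyl dihydrochalcone 20 (not isolated)
Conditions: H2 (1 atm), 10% Pd/C, EtOAc/MeOH, rt
Reagents that add atoms: none
Why: Heterogeneous hydrogenation that first saturates the enone C=C bond to give 20 and then hydrogenolyses both benzyl ethers, while the ketone, hindered and chelated by the two freed ortho hydroxyls, should resist reduction.

**Compound list**

1 | 2,4,6-trihydroxybenzaldehyde | O=Cc1c(O)cc(O)cc1O | starting material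
2 | 3-chloro-3-methylbut-1-yne | CC(C)(Cl)C#C | starting material
3 | 2,6-dihydroxy-4-[(2-methylbut-3-yn-2-yl)oxy]benzaldehyde | O=Cc1c(O)cc(OC(C)(C)C#C)cc1O | intermediate
4 | 2,4,6-trihydroxy-3-(3-methylbuta-1,2-dien-1-yl)benzaldehyde | O=Cc1c(O)cc(O)c(C=C=C(C)C)c1O | intermediate (not isolated)
5 | 5,7-dihydroxy-2,2-dimethyl-2H-chromene-6-carbaldehyde | CC1(C)C=Cc2c(O1)cc(O)c(C=O)c2O | intermediate
6 | 5,7-dihydroxy-2,2-dimethylchroman-6-carbaldehyde | CC1(C)CCc2c(O1)cc(O)c(C=O)c2O | intermediate
7 | 5,7-bis(benzyloxy)-2,2-dimethylchroman-6-carbaldehyde | CC1(C)CCc2c(O1)cc(OCc3ccccc3)c(C=O)c2OCc4ccccc4 | intermediate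
8 | (E)-5,7-bis(benzyloxy)-2,2-dimethylchroman-6-carbaldehyde oxime | CC1(C)CCc2c(O1)cc(OCc3ccccc3)c(/C=N/O)c2OCc4ccccc4 | intermediate
9 | 5,7-bis(benzyloxy)-2,2-dimethylchroman-6-carbonitrile oxide | CC1(C)CCc2c(O1)cc(OCc3ccccc3)c(C#[N+][O-])c2OCc4ccccc4 | intermediate
10 | 4-hydroxybenzaldehyde | O=Cc1ccc(O)cc1 | starting material
11 | 4-[(2-methylbut-3-yn-2-yl)oxy]benzaldehyde | O=Cc1ccc(OC(C)(C)C#C)cc1 | intermediate
12 | 4-hydroxy-3-(3-methylbuta-1,2-dien-1-yl)benzaldehyde | O=Cc1ccc(O)c(C=C=C(C)C)c1 | intermediate (not isolated)
13 | 2,2-dimethyl-2H-chromene-6-carbaldehyde | CC1(C)C=Cc2cc(C=O)ccc2O1 | intermediate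
14 | 2,2-dimethylchroman-6-carbaldehyde | CC1(C)CCc2cc(C=O)ccc2O1 | intermediate
15 | 2,2-dimethyl-6-vinylchroman | CC1(C)CCc2cc(C=C)ccc2O1 | intermediate
16 | racemic 3-[5,7-bis(benzyloxy)-2,2-dimethylchroman-6-yl]-5-(2,2-dimethylchroman-6-yl)-4,5-dihydroisoxazole | CC1(C)CCc2cc(C3CC(=NO3)c3c(OCc4ccccc4)cc4c(c3OCc3ccccc3)CCC(C)(C)O4)ccc2O1 | intermediate
17 | racemic 3-[5,7-bis(benzyloxy)-2,2-dimethylchroman-6-yl]-1-(2,2-dimethylchroman-6-yl)-3-iminopropan-1-ol | CC1(C)CCc2cc(C(O)CC(=N)c3c(OCc4ccccc4)cc4c(c3OCc3ccccc3)CCC(C)(C)O4)ccc2O1 | intermediate (not isolated)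
18 | racemic 1-[5,7-bis(benzyloxy)-2,2-dimethylchroman-6-yl]-3-(2,2-dimethylchroman-6-yl)-3-hydroxypropan-1-one | CC1(C)CCc2cc(C(O)CC(=O)c3c(OCc4ccccc4)cc4c(c3OCc3ccccc3)CCC(C)(C)O4)ccc2O1 | intermediate
19 | (E)-1-[5,7-bis(benzyloxy)-2,2-dimethylchroman-6-yl]-3-(2,2-dimethylchroman-6-yl)prop-2-en-1-one | CC1(C)CCc2cc(/C=C/C(=O)c3c(OCc4ccccc4)cc4c(c3OCc3ccccc3)CCC(C)(C)O4)ccc2O1 | intermediate
20 | 1-[5,7-bis(benzyloxy)-2,2-dimethylchroman-6-yl]-3-(2,2-dimethylchroman-6-yl)propan-1-one | CC1(C)CCc2cc(CCC(=O)c3c(OCc4ccccc4)cc4c(c3OCc3ccccc3)CCC(C)(C)O4)ccc2O1 | intermediate (not isolated)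
21 | 1-(5,7-dihydroxy-2,2-dimethylchroman-6-yl)-3-(2,2-dimethylchroman-6-yl)propan-1-one (CNP0080574.0, achiral) | CC1(C)CCc2cc(CCC(=O)c3c(O)cc4c(c3O)CCC(C)(C)O4)ccc2O1 | target

**Step count**

Total: 14 steps. Longest linear sequence: 10 steps (steps 1–6, then 11–14); the ring B branch (steps 7–10) has 4 steps.

**Steps most likely to fail**

Step 11 (key step). The doubly ortho-substituted dipole may add so slowly that isomerisation to the isocyanate or polymerisation of the electron-rich styrene takes over. The fallback makes the Cα–Cβ bond by an aldol condensation and sets out from aldehyde 7. MeMgBr in THF at 0 °C should give racemic 1-[5,7-bis(benzyloxy)-2,2-dimethylchroman-6-yl]ethan-1-ol F2. Dess–Martin periodinane in CH2Cl2 should then give 1-[5,7-bis(benzyloxy)-2,2-dimethylchroman-6-yl]ethan-1-one F3. Claisen–Schmidt condensation of F3 with aldehyde 14 (KOH, EtOH, room temperature) should give chalcone 19, where the route is rejoined before step 14.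

Step 1. Alkylation may not stop at the 4-hydroxyl, so that an ortho hydroxyl or a ring carbon is alkylated as well. The fallback attaches the pyran carbons at carbon instead of oxygen and sets out again from 1. Friedel–Crafts prenylation with 2-methylbut-3-en-2-ol and BF3·OEt2 in dioxane at room temperature should give 2,4,6-trihydroxy-3-(3-methylbut-2-en-1-yl)benzaldehyde F1. Warming F1 with catalytic TsOH·H2O in toluene should add the hydroxyl para to the formyl group across the prenyl double bond (Markovnikov hydroalkoxylation; the ortho hydroxyl is held by its hydrogen bond to the aldehyde). This gives chroman 6 directly, so the route is rejoined at step 4 and steps 2 and 3 are not needed. Any isomer closed on the ortho hydroxyl would be removed by chromatography.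

Step 12. The ketimine may be reduced further to an amino alcohol, benzyl ethers may be lost on the nickel surface, or the hindered ketimine may hydrolyse sluggishly. The fallback opens the ring without any reduction and sets out from isoxazoline 16. LiN(iPr)2 in THF at −78 °C, then warming to 0 °C, should remove a C4 proton and expel the ring oxygen from C5 (E1cB ring opening). This should give (E)-1-[5,7-bis(benzyloxy)-2,2-dimethylchroman-6-yl]-3-(2,2-dimethylchroman-6-yl)prop-2-en-1-one oxime F4, with the oxime geometry not controlled. Oxime exchange with aqueous glyoxylic acid in THF at 40 °C should then release chalcone 19, where the route is rejoined before step 14.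

**Further compounds**

F1 | step 1 | 2,4,6-trihydroxy-3-(3-methylbut-2-en-1-yl)benzaldehyde | O=Cc1c(O)cc(O)c(CC=C(C)C)c1O
F2 | step 11 | racemic 1-[5,7-bis(benzyloxy)-2,2-dimethylchroman-6-yl]ethan-1-ol | CC(O)c1c(OCc2ccccc2)cc3c(c1OCc4ccccc4)CCC(C)(C)O3
F3 | step 11 | 1-[5,7-bis(benzyloxy)-2,2-dimethylchroman-6-yl]ethan-1-one | CC(=O)c1c(OCc2ccccc2)cc3c(c1OCc4ccccc4)CCC(C)(C)O3
F4 | step 12 | (E)-1-[5,7-bis(benzyloxy)-2,2-dimethylchroman-6-yl]-3-(2,2-dimethylchroman-6-yl)prop-2-en-1-one oxime | CC1(C)CCc2cc(/C=C/C(=NO)c3c(OCc4ccccc4)cc4c(c3OCc3ccccc3)CCC(C)(C)O4)ccc2O1
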